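**Remarks (assumptions, one line each)**
- Locants: chain and ring atoms are numbered in the order they appear in the target SMILES (C-1, C-2, C-3, O-4, C-5 … C-16, O-17, C-18 … C-24); the methyl groups on C-13, C-20 and C-23 are 13-Me, 20-Me and 23-Me. In these locants the target is (8S,11S,13R,15S,19R,20R,22R,23R).
- Compounds 13–15 are pairs of C-20 epimers (C-20 is not controlled when it is made); their SMILES leave C-20 undefined.
- The ketoreductase of step 6 is assumed to be chosen from a commercial panel so that it reduces the (4S)-ketone and leaves the (4R)-ketone.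

## Analysis of the target

Target 22 (C25H32O6) is hexacyclic. It contains a spiro α,β-unsaturated δ-lactone (C-2, O-4, C-5, C-6=C-7, spiro C-8), a cyclohexane ring B (C-8, C-9, C-10, C-11, C-22, C-23) and a cyclopentane (C-11, C-19, C-20, C-21, C-22). These are fused to a bicyclo[2.2.2]octanone with bridgeheads C-13 and C-19 and bridges C-24(=O)–C-20, C-14–C-15 and C-12–C-11, and to a γ-lactone (C-15, C-16, O-17, C-18, C-19). There are eight stereocentres; six are fully substituted (C-8, C-11, C-13, C-19, C-20, C-23) and two bear hydrogen (C-15, C-22). C-11, C-13, C-19 and C-20 are locked to each other by the cage, and H-22 is cis to C-12 (cis-fused cyclopentane on ring B). The 23-OH is cis to C-21 and to C-7 and trans to C-2, and at C-15 the lactone carbonyl lies on the side of the ketone bridge.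

The decisive feature is the ring C-13/C-14/C-15/C-19/C-20/C-24. It carries O on C-24, methyls on C-13 and C-20, the carboxyl C-16 on C-15 and C-18 on C-19, which is the substitution pattern of a dearomatised 5-hydroxy-4,6-dimethylphthalide. Together with the C-11–C-12 bridge this is the retron of an intramolecular Diels–Alder reaction of a cyclohexa-2,4-dienone. The unit C-23(OH)–C-22–C-11(=C-12) is the retron of a carbonyl-ene reaction of an (E)-geranyl-type alkene. The terpenoid half counts as geranyl + acetyl + acrylate.

Sensitive points are the epimerisable C-15, the tertiary 23-OH (vinylogous retro-aldol, trans-lactonisation onto C-5) and the Michael-acceptor lactone. The main difficulties are three. C-20 cannot be alkylated once the cage exists, because its enolate would be a bridgehead olefin, so the quaternary centre must be present before the cage is closed. C-20 is remote from the ring-B stereocentres when it is made. The C-11–C-19 bond joins two quaternary carbons.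

## Retrosynthetic reasoning

**22 ⇒ 19 (C-6=C-7 and C-14–C-15).** The last operations are redox adjustments only. The C-6=C-7 bond is cut back to the α-selenide 19 and the C-15 hydrogen to the C-14=C-15 alkylidene lactone. This order is chosen because in 17 the δ-lactone is the only enolisable carbonyl (the cage lactone is unsaturated, the C-24 ketone has no α-H). The selenium can therefore be placed without regiochemical competition, the cage alkene can be reduced while no second enoate is present, and the final selenoxide elimination is neutral and cannot epimerise C-15.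

**17 ⇒ 16 (O-4–C-2).** The spirolactone is opened at the tertiary C–O bond to an isopropenyl group on C-8 and a tert-butyl propanoate arm. The forward reaction is a Markovnikov hydro-acyloxylation. Keeping the lactone open until after the cage is built matters for two reasons: the isopropenyl group is small and planar enough to sit axial in the ene transition state (see below), and no alkene other than C-11=C-12 is within reach of the diene.

**16 ⇒ 15 (C-11–C-19 and C-12–C-13, key step).** Both bonds of the bicyclo[2.2.2]octene are cut in a retro-Diels–Alder sense. This gives the 6,6-disubstituted cyclohexa-2,4-dienone 15, in which C-20 already carries its methyl and the C-21 tether, and the exocyclic methylene C-11=C-12 of ring B. One thermal step then closes two rings and sets C-11, C-13 and C-19; the precursor has only one carbocycle more than an acyclic terpenoid attached to a phthalide.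

**15 ⇒ 14 ⇒ 13 (13-Me; C-22–C-23).** The 13-methyl is traced to a bromine. That bromine blocks the less hindered ortho carbon during dearomatisation and is exchanged by cross-coupling on the dienone. Ring B is opened at C-22–C-23 by a retro Type II carbonyl-ene reaction to the methyl ketone 13. The (E)-alkene geometry fixes OH cis to C-21, and the C-8 stereocentre next to the ketone controls which chair is used.

**13 ⇒ 4 + 11 (C-20–C-21).** The quaternary C-20 is made by C-alkylation of the phenoxide of 4 with the allylic bromide 11. C-21 is allylic only before ring B is closed, which dictates the order alkylation → ene → cycloaddition. C-20 cannot be controlled here, because it is remote from C-8. The cycloaddition later accepts only one C-20 epimer, and the other can be re-equilibrated (see the key-step fallback).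

**11 ⇒ 9 ⇒ 8 ⇒ 6 + 7 ⇒ 5.** The bromide comes from the acetate 9. The quaternary C-8 comes from a Michael addition of the ketone 6 to acrylate 7. Ketone 6 comes from geranyl acetate 5 by an ene-type acetylation of the distal alkene, which installs C-23, 23-Me and the isopropenyl group in one step. Absolute configuration enters by enzymatic resolution of 8.

**4 ⇒ 3 ⇒ 2 ⇒ 1.** The bromophthalide is made from acid 1 by reduction, double bromination and carbonylative lactonisation of the bromide next to the CH2OH group.

## Alternatives that were turned down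

**Alternative 1: (the textbook disconnection)** Cut the bicyclo[2.2.2]octane by an intermolecular Diels–Alder reaction and close the cyclopentane afterwards. The masked o-benzoquinone A1 (from the 4-methoxy analogue of 4) would add to the exocyclic alkene of a finished ring-B iodide A2; the ketal oxygens would be removed reductively, C-20 methylated and then alkylated by C-21. It was turned down because the dienophile is an unactivated 1,1-disubstituted alkene flanked by a quaternary carbon, so an intermolecular cycloaddition has neither rate nor a link between the face of ring B and the sense of the cage. The order of the two C-20 alkylations is also forced (methyl first, since after ring closure the C-20 enolate is a bridgehead olefin). Four redox and alkylation steps are added to do what the tether does for free.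

**Alternative 2:** Join the halves by a [4+3] cycloaddition of the oxyallyl cation from bromoketone A4 to the s-cis diene A3 (bonds C-20–C-21 and C-12–C-13, giving A5), then close C-11–C-19 by a hydrogen-atom-transfer radical cyclisation that would also set C-22 and C-15. This is attractive because the facial selectivity would be set at a diene next to C-23. It was turned down because both partners are unsymmetrical (head-to-head versus head-to-tail regiochemistry is only weakly biased), and the compact and extended transition states lead to different cage/ring-B relationships. The radical step needs H-atom transfer to a tetrasubstituted alkene and bond formation between two quaternary carbons, and A3 and A4 each cost several steps.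

**Alternative 3:** Copy the biosynthesis literally: cationic polyene cyclisation of the dearomatised epoxy-farnesyl dienone A6 to an A/B decalin, then oxidative cleavage and 1,2-shift of ring A to the spirolactone, and cage formation last. It was turned down because a chair–chair cyclisation delivers the C-22 epimer (H-22 trans to 23-Me is what the cage needs as cis). The ring-A rearrangement requires a cation at C-8 generated by C–H abstraction, for which there is no selective reagent. The route also carries the labile allyl dienone through many steps.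

Key step: step 12

## Steps

Step 1
Reactants: 1 3-hydroxy-2-methylbenzoic acid
Product: 2 3-(hydroxymethyl)-2-methylphenol
Conditions: BH3·SMe2, THF, 0 °C → reflux; MeOH quench
Reagents that add atoms: none
Why: Borane reduces the aryl carboxylic acid to the benzylic alcohol and leaves the phenol; no stereocentre.

Step 2
Reactants: 2 3-(hydroxymethyl)-2-methylphenol
Product: 3 4,6-dibromo-3-(hydroxymethyl)-2-methylphenol
Conditions: NBS (2.05 equiv), MeCN, 0 °C → rt
Reagents that add atoms: N-bromosuccinimide, O=C1CCC(=O)N1Br
Why: Electrophilic aromatic bromination at the only free ortho and para positions of the phenol (C-6 and C-4); the C-4 bromide becomes the lactone carbonyl site and the C-6 bromide the later 13-Me.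

Step 3
Reactants: 3 4,6-dibromo-3-(hydroxymethyl)-2-methylphenol
Product: 4 6-bromo-5-hydroxy-4-methyl-2-benzofuran-1(3H)-one
Conditions: CO (1 atm), Pd(OAc)2 (5 mol %), dppf, Et3N, DMF, 90 °C
Reagents that add atoms: carbon monoxide, [C-]#[O+]
Why: Pd-catalysed carbonylative lactonisation of an o-bromobenzyl alcohol; only the bromide next to CH2OH can trap its acyl-palladium intramolecularly, so the bromide ortho to the phenoxide is kept.

Step 4
Reactants: 5 geranyl acetate
Product: 6 (2E)-6-acetyl-3,7-dimethylocta-2,7-dien-1-yl acetate (racemic)
Conditions: Ac2O, ZnCl2, CH2Cl2, 0 °C → rt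
Reagents that add atoms: acetic anhydride, CC(=O)OC(C)=O
Why: Kondakov (ene-type) acylation of the more electron-rich 6,7-alkene (the 2,3-alkene is deactivated by the allylic acetate) gives the β,γ-unsaturated methyl ketone, installing C-23, 23-Me and the isopropenyl group; C-8 is formed racemic and is reset in step 5.

Step 5
Reactants: 6 (2E)-6-acetyl-3,7-dimethylocta-2,7-dien-1-yl acetate; 7 tert-butyl acrylate
Product: 8 tert-butyl (7E)-9-acetoxy-4-acetyl-7-methyl-4-(prop-1-en-2-yl)non-7-enoate (racemic)
Conditions: KOtBu (10 mol %), t-BuOH/THF, 0 °C, short reaction time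
Reagents that add atoms: none
Why: Michael addition through the thermodynamic, conjugated dienolate, which reacts at its α-carbon (deconjugative attack) to give the quaternary C-8; no asymmetric induction, hence racemic.

Step 6
Reactants: 8 tert-butyl (7E)-9-acetoxy-4-acetyl-7-methyl-4-(prop-1-en-2-yl)non-7-enoate (racemic)
Product: 9 tert-butyl (4R,7E)-9-acetoxy-4-acetyl-7-methyl-4-(prop-1-en-2-yl)non-7-enoate
Conditions: ketoreductase (KRED, panel-selected), NADP+, i-PrOH, phosphate buffer pH 7/DMSO, 30 °C, stopped near half conversion; chromatography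
Reagents that add atoms: none
Why: Enzymatic kinetic resolution of an α-quaternary methyl ketone: the enzyme reduces the (4S)-ketone to the carbinol and the (4R)-ketone, which carries the C-8 configuration of the target, is recovered.

Step 7
Reactants: 9 tert-butyl (4R,7E)-9-acetoxy-4-acetyl-7-methyl-4-(prop-1-en-2-yl)non-7-enoate
Product: 10 tert-butyl (4R,7E)-4-acetyl-9-hydroxy-7-methyl-4-(prop-1-en-2-yl)non-7-enoate
Conditions: K2CO3 (cat.), MeOH, 0 °C
Reagents that add atoms: none
Why: Methanolysis of the primary allylic acetate; the tert-butyl ester and the non-enolisable quaternary centre are untouched.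

Step 8
Reactants: 10 tert-butyl (4R,7E)-4-acetyl-9-hydroxy-7-methyl-4-(prop-1-en-2-yl)non-7-enoate
Product: 11 tert-butyl (4R,7E)-4-acetyl-9-bromo-7-methyl-4-(prop-1-en-2-yl)non-7-enoate
Conditions: CBr4, PPh3, CH2Cl2, 0 °C
Reagents that add atoms: tetrabromomethane, BrC(Br)(Br)Br
Why: Appel bromination of the primary allylic alcohol with retention of the (E)-alkene.

Step 9
Reactants: 4 6-bromo-5-hydroxy-4-methyl-2-benzofuran-1(3H)-one; 11 tert-butyl (4R,7E)-4-acetyl-9-bromo-7-methyl-4-(prop-1-en-2-yl)non-7-enoate
Product: 13 tert-butyl (4R,7E)-4-acetyl-9-[(4RS)-6-bromo-4-methyl-1,5-dioxo-1,3,4,5-tetrahydro-2-benzofuran-4-yl]-7-methyl-4-(prop-1-en-2-yl)non-7-enoate, via lithium phenoxide 12 (not isolated)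
Conditions: LiHMDS (1.0 equiv), toluene, 0 °C; then 11, 0 → 15 °C; product kept cold
Reagents that add atoms: none
Why: Alkylative dearomatisation: a tight lithium phenoxide in a non-polar solvent is C-alkylated by the allylic bromide at the methyl-bearing ortho carbon (the other ortho carbon carries Br, the para carbon the lactone carbonyl), creating quaternary C-20; C-20 is remote from C-8, so both epimers are expected.

Step 10
Reactants: 13 tert-butyl (4R,7E)-4-acetyl-9-[(4RS)-6-bromo-4-methyl-1,5-dioxo-1,3,4,5-tetrahydro-2-benzofuran-4-yl]-7-methyl-4-(prop-1-en-2-yl)non-7-enoate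
Product: 14 tert-butyl 3-[(1R,2R,3R)-3-{[(4RS)-6-bromo-4-methyl-1,5-dioxo-1,3,4,5-tetrahydro-2-benzofuran-4-yl]methyl}-2-hydroxy-2-methyl-4-methylidene-1-(prop-1-en-2-yl)cyclohexyl]propanoate
Conditions: Me2AlCl (3.5 equiv), CH2Cl2, −78 → −40 °C; Rochelle salt work-up
Reagents that add atoms: none
Why: Type II intramolecular carbonyl-ene reaction (C-22–C-23 bond, H from the C-12 methyl, exocyclic C-11=C-12) through a chair with the carbonyl oxygen axial; the (E)-alkene places C-21 equatorial, so 23-OH is cis to C-21, and at C-8 the planar isopropenyl group sits axial and the propanoate arm equatorial, so C-2 ends trans and C-7 cis to 23-OH.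

Step 11
Reactants: 14 tert-butyl 3-[(1R,2R,3R)-3-{[(4RS)-6-bromo-4-methyl-1,5-dioxo-1,3,4,5-tetrahydro-2-benzofuran-4-yl]methyl}-2-hydroxy-2-methyl-4-methylidene-1-(prop-1-en-2-yl)cyclohexyl]propanoate
Product: 15 tert-butyl 3-[(1R,2R,3R)-3-{[(4RS)-4,6-dimethyl-1,5-dioxo-1,3,4,5-tetrahydro-2-benzofuran-4-yl]methyl}-2-hydroxy-2-methyl-4-methylidene-1-(prop-1-en-2-yl)cyclohexyl]propanoate
Conditions: Me4Sn, Pd2(dba)3 (2.5 mol %), AsPh3, CuI, NMP, 45 °C
Reagents that add atoms: tetramethylstannane, C[Sn](C)(C)C
Why: Stille methylation of the α-bromo dienone (an activated vinyl bromide) installs 13-Me below the temperature at which the cycloaddition starts; no stereocentre is touched.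

Step 12
Reactants: 15 tert-butyl 3-[(1R,2R,3R)-3-{[(4RS)-4,6-dimethyl-1,5-dioxo-1,3,4,5-tetrahydro-2-benzofuran-4-yl]methyl}-2-hydroxy-2-methyl-4-methylidene-1-(prop-1-en-2-yl)cyclohexyl]propanoate (the (20R)-epimer reacts)
Product: 16 cage ester: the O-4–C-2 seco, 14,15-didehydro form of 22 with an isopropenyl group (C-1, C-2, C-3) and a 2-(tert-butoxycarbonyl)ethyl arm (C-7, C-6, C-5) on C-8
Conditions: toluene (0.01 M), BHT (cat.), 140 °C, sealed tube
Reagents that add atoms: none
Why: A thermal intramolecular [4+2] cycloaddition joins the dienone diene C-19=C-15–C-14=C-13 to the exocyclic alkene C-11=C-12, forming C-11–C-19 and C-12–C-13 in one step. The closest known reaction type is the intramolecular Diels–Alder reaction of 6-(but-3-enyl)cyclohexa-2,4-dienones to isotwistanes. The cyclopentane (C-11, C-19, C-20, C-21, C-22) closes in the fused mode over the two-atom tether C-21–C-22, and the C-12–C-13 bond completes the six-membered ring C-11/C-12/C-13/C-24/C-20/C-19, i.e. the bicyclo[2.2.2]octene. C-13 and C-19 are set by C-20, because the alkene can only reach the diene face that carries C-21. C-11 is set by C-22, because the short tether allows only the cis-fused five-membered ring on ring B. Regiochemistry is fixed by the tether, and the electron-poor lactone-dienone pairs well with the unactivated alkene. The selectivity needed is between the C-20 epimers: only (20R)-15 can fold, since the (20S)-epimer would need a trans-fused cyclopentane inside the cage and is recovered unchanged. Dimerisation of the tetrasubstituted dienone is suppressed by dilution, and the isopropenyl group is out of reach of the diene.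

Step 13
Reactants: 16 cage ester
Product: 17 14,15-didehydro-6,7-dihydro-22 (saturated spiro δ-lactone, unsaturated cage lactone)
Conditions: Co(salen) catalyst (5 mol %), N-fluoro-2,4,6-trimethylpyridinium tetrafluoroborate, PhSiH3, PhCF3, 0 °C → rt
Reagents that add atoms: none
Why: Cobalt-hydride H-atom transfer to the 1,1-disubstituted isopropenyl group, oxidation to the tertiary cation at C-2 and capture by the ester carbonyl with loss of isobutene (Markovnikov hydro-acyloxylation) close the spirolactone; the electron-poor C-14=C-15 is inert and C-2 is not stereogenic.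

Step 14
Reactants: 17 14,15-didehydro-6,7-dihydro-22
Product: 19 6-(phenylselanyl)-14,15-didehydro-6,7-dihydro-22 (C-6 epimers), via dilithium enolate 18 (not isolated)
Conditions: LDA (2.2 equiv), THF, −78 °C; PhSeBr, −78 °C
Reagents that add atoms: phenylselenyl bromide, Br[Se]c1ccccc1
Why: α-Selenation of the only enolisable carbonyl (the cage lactone has no α-H and the C-24 ketone lies between two quaternary carbons), the second equivalent of base being taken by the 23-OH; the new C-6 centre is removed in step 15.

Step 15
Reactants: 19 6-(phenylselanyl)-14,15-didehydro-6,7-dihydro-22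
Product: 22 target CNP0222978.3, via dihydro selenide 20 (not isolated), via selenoxide 21 (not isolated)
Conditions: NaBH4, THF/MeOH, 0 °C; AcOH quench; then H2O2, pyridine, CH2Cl2, 0 °C → rt
Reagents that add atoms: none
Why: Hydride adds 1,4 to the strained s-cis alkylidene lactone (the only conjugated alkene present) and the lactone enolate is protonated at C-15, whose two faces differ only by 20-Me versus the C-10 methylene, so the (15S)-isomer is taken on after separation and the 15-epimer is returned by base equilibration; selenoxide syn-elimination then gives C-6=C-7 under neutral conditions that leave C-15 untouched.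

## Compound list

1 | 3-hydroxy-2-methylbenzoic acid | Cc1c(O)cccc1C(=O)O | starting material
2 | 3-(hydroxymethyl)-2-methylphenol | Cc1c(O)cccc1CO | intermediate
3 | 4,6-dibromo-3-(hydroxymethyl)-2-methylphenol | Cc1c(O)c(Br)cc(Br)c1CO | intermediate
4 | 6-bromo-5-hydroxy-4-methyl-2-benzofuran-1(3H)-one | Cc1c(O)c(Br)cc2c1COC2=O | intermediate
5 | geranyl acetate, (2E)-3,7-dimethylocta-2,6-dien-1-yl acetate | CC(C)=CCC/C(C)=C/COC(C)=O | starting material
6 | (2E)-6-acetyl-3,7-dimethylocta-2,7-dien-1-yl acetate (racemic) | CC(=C)C(C(C)=O)CC/C(C)=C/COC(C)=O | intermediate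
7 | tert-butyl acrylate | C=CC(=O)OC(C)(C)C | starting material
8 | tert-butyl (7E)-9-acetoxy-4-acetyl-7-methyl-4-(prop-1-en-2-yl)non-7-enoate (racemic) | CC(C)(C)OC(=O)CCC(C(C)=O)(C(C)=C)CC/C(C)=C/COC(C)=O | intermediate
9 | tert-butyl (4R,7E)-9-acetoxy-4-acetyl-7-methyl-4-(prop-1-en-2-yl)non-7-enoate | CC(C)(C)OC(=O)CC[C@@](C(C)=O)(C(C)=C)CC/C(C)=C/COC(C)=O | intermediate
10 | tert-butyl (4R,7E)-4-acetyl-9-hydroxy-7-methyl-4-(prop-1-en-2-yl)non-7-enoate | CC(C)(C)OC(=O)CC[C@@](C(C)=O)(C(C)=C)CC/C(C)=C/CO | intermediate
11 | tert-butyl (4R,7E)-4-acetyl-9-bromo-7-methyl-4-(prop-1-en-2-yl)non-7-enoate | CC(C)(C)OC(=O)CC[C@@](C(C)=O)(C(C)=C)CC/C(C)=C/CBr | intermediate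
12 | lithium 6-bromo-4-methyl-1-oxo-1,3-dihydro-2-benzofuran-5-olate | [Li+].Cc1c([O-])c(Br)cc2c1COC2=O | intermediate
13 | tert-butyl (4R,7E)-4-acetyl-9-[(4RS)-6-bromo-4-methyl-1,5-dioxo-1,3,4,5-tetrahydro-2-benzofuran-4-yl]-7-methyl-4-(prop-1-en-2-yl)non-7-enoate (C-20 epimer pair) | CC(C)(C)OC(=O)CC[C@@](C(C)=O)(C(C)=C)CC/C(C)=C/CC1(C)C(=O)C(Br)=CC2=C1COC2=O | intermediate
14 | tert-butyl 3-[(1R,2R,3R)-3-{[(4RS)-6-bromo-4-methyl-1,5-dioxo-1,3,4,5-tetrahydro-2-benzofuran-4-yl]methyl}-2-hydroxy-2-methyl-4-methylidene-1-(prop-1-en-2-yl)cyclohexyl]propanoate (C-20 epimer pair) | CC(C)(C)OC(=O)CC[C@@]1(C(C)=C)CCC(=C)[C@@H](CC2(C)C(=O)C(Br)=CC3=C2COC3=O)[C@@]1(C)O | intermediate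
15 | tert-butyl 3-[(1R,2R,3R)-3-{[(4RS)-4,6-dimethyl-1,5-dioxo-1,3,4,5-tetrahydro-2-benzofuran-4-yl]methyl}-2-hydroxy-2-methyl-4-methylidene-1-(prop-1-en-2-yl)cyclohexyl]propanoate (C-20 epimer pair; the (20R)-epimer has [C@@] at the dienone quaternary carbon) | CC(C)(C)OC(=O)CC[C@@]1(C(C)=C)CCC(=C)[C@@H](CC2(C)C(=O)C(C)=CC3=C2COC3=O)[C@@]1(C)O | intermediate
16 | cage ester: O-4–C-2 seco, 14,15-didehydro form of 22 with isopropenyl and 2-(tert-butoxycarbonyl)ethyl on C-8; C-8, C-11, C-13, C-19, C-20, C-22, C-23 as in 22 | CC(C)(C)OC(=O)CC[C@@]2(C(C)=C)CC[C@@]13C[C@@]4(C)C=C5C(=O)OC[C@]51[C@@](C)(C[C@H]3[C@@]2(C)O)C4=O | intermediate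
17 | 14,15-didehydro-6,7-dihydro-22 | CC1(C)OC(=O)CC[C@]12CC[C@@]13C[C@@]4(C)C=C5C(=O)OC[C@]51[C@@](C)(C[C@H]3[C@@]2(C)O)C4=O | intermediate
18 | dilithium salt of 17 (δ-lactone enolate and C-23 alkoxide) | [Li+].[Li+].CC1(C)OC([O-])=CC[C@]12CC[C@@]13C[C@@]4(C)C=C5C(=O)OC[C@]51[C@@](C)(C[C@H]3[C@@]2(C)[O-])C4=O | intermediate
19 | 6-(phenylselanyl)-14,15-didehydro-6,7-dihydro-22 (C-6 epimers) | CC1(C)OC(=O)C([Se]c6ccccc6)C[C@]12CC[C@@]13C[C@@]4(C)C=C5C(=O)OC[C@]51[C@@](C)(C[C@H]3[C@@]2(C)O)C4=O | intermediate
20 | 6-(phenylselanyl)-6,7-dihydro-22 (C-6 epimers) | CC1(C)OC(=O)C([Se]c6ccccc6)C[C@]12CC[C@@]13C[C@@]4(C)C[C@@H]5C(=O)OC[C@]51[C@@](C)(C[C@H]3[C@@]2(C)O)C4=O | intermediate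
21 | selenoxide of 20 | CC1(C)OC(=O)C([Se](=O)c6ccccc6)C[C@]12CC[C@@]13C[C@@]4(C)C[C@@H]5C(=O)OC[C@]51[C@@](C)(C[C@H]3[C@@]2(C)O)C4=O | intermediate
22 | CNP0222978.3, (8S,11S,13R,15S,19R,20R,22R,23R) in the locants defined above | CC1(C)OC(=O)C=C[C@]12CC[C@@]13C[C@@]4(C)C[C@@H]5C(=O)OC[C@]51[C@@](C)(C[C@H]3[C@@]2(C)O)C4=O | target

## Step count and least certain steps

Total: 15 steps. Longest linear sequence: 12 steps (steps 4–15, from geranyl acetate 5); the arene branch (steps 1–3) joins at step 9.

**Step 12 (key step).** What is most likely to go wrong is the stereochemical mismatch at C-20: only one of the two C-20 epimers of 15 can fold, so the other accumulates unchanged. Prolonged heating of material that cannot cyclise also invites decomposition, and the C-11–C-19 bond joins two fully substituted carbons, so the reaction may be slow. Fallback: the recovered (20S)-epimer of 15 is irradiated (365 nm, benzene, rt, no nucleophile). This opens the dienone electrocyclically to the dienylketene F1, which recloses thermally on either face and so returns the epimer mixture 15, which is heated again. This photochemical ring opening and reclosure is the known way to scramble C-6 of 6,6-disubstituted cyclohexa-2,4-dienones; it sets out from 15 and comes back to 15.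

**Step 9.** The phenoxide is ambident and electron-poor (para-acyl, ortho-bromo), so O-alkylation to the aryl allyl ether may dominate over C-alkylation. The C-allyl dienone can also revert by [3,3] shift if warmed. Fallback: the more electron-rich phenol 3 (a para bromide in place of the lactone carbonyl) is alkylated with 11 under the same conditions to the dienone F2. The lactone is then closed on the dienone by Pd-catalysed carbonylative lactonisation of the C-15 bromide with the neighbouring CH2OH (CO, Et3N, 40 °C), which gives 13.

**Step 10.** The Lewis acid may trigger a [3,3] shift of the still allylic C-21 group or a dienone–phenol rearrangement before the ene reaction. The chair with the isopropenyl group equatorial may also compete, giving the wrong C-8/C-23 relationship. Fallback: the ene reaction is run before the union, on the allylic alcohol 10 (no dienone present), to give the diol F3. Its primary hydroxyl is converted into the iodide F4 (I2, PPh3, imidazole), and F4 alkylates the phenoxide 12 to give 14 directly. This exchanges the acid-sensitivity risk for a slower C-alkylation with a non-allylic iodide.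

**Step 15.** Protonation at C-15 has little facial bias (20-Me on one side, the C-10 methylene on the other), so an epimer mixture is likely. The borohydride medium may also open the spirolactone towards the 23-alkoxide. Fallback: 19 is first oxidised (H2O2, pyridine) to the bis-enoate F5. The cage alkene of F5 is then reduced with an ene-reductase of the Old Yellow Enzyme family (NADPH recycling), which delivers hydride to C-14 and a proton to C-15 under enzyme control and leaves the hindered, s-trans spirolactone enoate alone, giving 22.

**Step 6.** The enzyme may not distinguish the enantiomers well, because two of the three substituents on C-8 begin with CH2CH2. Fallback: C-8 is set by a chiral-imine Michael addition instead. Ketone 6 is condensed with (S)-1-phenylethylamine to the imine F6 (the amine enantiomer to be chosen by trial). Its secondary enamine tautomer adds to 7 to give the adduct imine F7, and mild aqueous acid hydrolysis gives 9 without a resolution.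

## Further compounds

F1 | step 12 | dienylketene from electrocyclic opening of (20S)-15 (C-24–C-20 bond broken) | CC(C)(C)OC(=O)CC[C@@]1(C(C)=C)CCC(=C)[C@@H](CC(C)=C2COC(=O)/C2=C/C(C)=C=O)[C@@]1(C)O
F2 | step 9 | tert-butyl (4R,7E)-4-acetyl-9-[(1RS)-3,5-dibromo-6-(hydroxymethyl)-1-methyl-2-oxocyclohexa-3,5-dien-1-yl]-7-methyl-4-(prop-1-en-2-yl)non-7-enoate | CC(C)(C)OC(=O)CC[C@@](C(C)=O)(C(C)=C)CC/C(C)=C/CC1(C)C(=O)C(Br)=CC(Br)=C1CO
F3 | step 10 | tert-butyl 3-[2-hydroxy-3-(hydroxymethyl)-2-methyl-4-methylidene-1-(prop-1-en-2-yl)cyclohexyl]propanoate, ring-B configuration as in 14 | CC(C)(C)OC(=O)CC[C@@]1(C(C)=C)CCC(=C)[C@@H](CO)[C@@]1(C)O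
F4 | step 10 | tert-butyl 3-[2-hydroxy-3-(iodomethyl)-2-methyl-4-methylidene-1-(prop-1-en-2-yl)cyclohexyl]propanoate, ring-B configuration as in 14 | CC(C)(C)OC(=O)CC[C@@]1(C(C)=C)CCC(=C)[C@@H](CI)[C@@]1(C)O
F5 | step 15 | 14,15-didehydro-22 (bis-enoate) | CC1(C)OC(=O)C=C[C@]12CC[C@@]13C[C@@]4(C)C=C5C(=O)OC[C@]51[C@@](C)(C[C@H]3[C@@]2(C)O)C4=O
F6 | step 6 | (S)-1-phenylethyl imine of 6 | CC(=C)C(C(C)=N[C@@H](C)c1ccccc1)CC/C(C)=C/COC(C)=O
F7 | step 6 | (S)-1-phenylethyl imine of 9 | CC(C)(C)OC(=O)CC[C@@](C(C)=N[C@@H](C)c1ccccc1)(C(C)=C)CC/C(C)=C/COC(C)=O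
A1 | alternative 1 | 4,4-dimethoxy-6-methyl-2-benzofuran-1,5(3H,4H)-dione | COC1(OC)C(=O)C(C)=CC2=C1COC2=O
A2 | alternative 1 | 11-hydroxy-10-(iodomethyl)-1,1,11-trimethyl-9-methylidene-2-oxaspiro[5.5]undec-4-en-3-one, configuration as ring B of 22 | CC1(C)OC(=O)C=C[C@]12CCC(=C)[C@@H](CI)[C@@]2(C)O
A3 | alternative 2 | 11-hydroxy-1,1,11-trimethyl-9,10-dimethylidene-2-oxaspiro[5.5]undec-4-en-3-one | CC1(C)OC(=O)C=C[C@]12CCC(=C)C(=C)[C@@]2(C)O
A4 | alternative 2 | 6-bromo-4,6-dimethyl-6,7-dihydro-2-benzofuran-1,5(3H,4H)-dione | CC1C(=O)C(C)(Br)CC2=C1COC2=O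
A5 | alternative 2 | [4+3] cycloadduct with bonds C-20–C-21 and C-12–C-13, alkene C-11=C-22, butenolide C-15=C-19 | CC1(C)OC(=O)C=C[C@]12CCC3=C(C[C@@]4(C)C(=O)[C@@](C)(C3)CC5=C4COC5=O)[C@@]2(C)O
A6 | alternative 3 | 4-{(2E,6E)-9-[(2S)-3,3-dimethyloxiran-2-yl]-3,7-dimethylnona-2,6-dien-1-yl}-4,6-dimethyl-2-benzofuran-1,5(3H,4H)-dione | CC1(C)O[C@H]1CC/C(C)=C/CC/C(C)=C/CC2(C)C(=O)C(C)=CC3=C2COC3=O
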